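## Retrosynthetic overview

1. Target 18 (quinoline numbering; stereocentre C6, R) ⇐ N-methylation and Beckmann nitrogen insertion from methyl ketone 13. The chain CH2CH2N(Me)C(=O)CH3 is a 3-oxobutyl group plus one nitrogen atom.
2. Pyridine ring (formed second) ⇐ enone 6: iodide at C4a, B-alkyl coupling for C4a–C4, ammonia for N1–C2 and N1–C8a. The C4a=C5 enone bond moves into the aromatic ring and fixes the annulation to the C4a side (annulation at C8 would give the enantiomeric skeleton).
3. Carbocycle (formed first, key step) ⇐ achiral diketo aldehyde 4 by a catalyst-controlled desymmetrizing aldol condensation. It forms C4a–C5 (methyl carbon of one arm to the formyl carbon) and makes C6 stereogenic.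
4. Enabling feature: C6 carries the ring arm C7–C8–C8a–C4a and the side-chain arm CH2–CH2–[N]–C(=O)–CH3. Without N both are the same 3-oxobutyl unit, with the formyl carbon C5 on the mirror plane between them.
5. 4 ⇐ twofold Michael addition of (3,4-dimethoxyphenyl)acetaldehyde 1 to methyl vinyl ketone 2.

Key step: step 2

Assumption: the sense in which a given amine catalyst selects between the two arms of 4 cannot be derived with certainty from the closest precedents. The route is written with the quinine-derived primary amine; its quinidine-derived pseudo-enantiomer would take its place if the former should favour the (S)-enone.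

## Route

Step 1
Reactants: 1 (3,4-dimethoxyphenyl)acetaldehyde; 2 but-3-en-2-one (methyl vinyl ketone, 2.5 equiv)
Product: 4 2-(3,4-dimethoxyphenyl)-5-oxo-2-(3-oxobutyl)hexanal, via mono-Michael adduct 3 (not isolated)
Conditions: DBU (10 mol %), THF, −20 °C to 0 °C, slow addition of 1 to 2 and DBU; AcOH quench
Reagents that add atoms: none
Why: Twofold base-catalysed Michael addition: the benzylic, formyl-activated α-position is the only site deprotonated readily at this base strength, so both C–C bonds should form there before a ketone enolate can start an aldol reaction, and 4 is achiral because the centre of 3 becomes a prochiral quaternary carbon.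

Step 2
Reactants: 4 2-(3,4-dimethoxyphenyl)-5-oxo-2-(3-oxobutyl)hexanal
Product: 6 (4R)-4-(3,4-dimethoxyphenyl)-4-(3-oxobutyl)cyclohex-2-en-1-one, via aldol adduct 5 (not isolated)
Conditions: 9-amino-9-deoxy-epi-quinine (20 mol %), AcOH (60 mol %), toluene, 0 °C to rt
Reagents that add atoms: none
Why: Proposed new method: the primary amine condenses with either 3-oxobutyl arm of 4 to the methyl-side enamine, which adds to the formyl carbon (aldol adduct 5, held largely as its iminium), and loss of water followed by hydrolysis should release enone 6 and the catalyst; the closest known reaction types are the amine-catalysed desymmetrizing aldol condensations of prochiral di- and triketones (Hajos–Parrish–Eder–Sauer–Wiechert cyclization, cyclization of 4-substituted heptane-2,6-diones to 5-substituted 3-methylcyclohexenones) and the ring-closing half of the Robinson annulation of α,α-disubstituted aldehydes. The carbocycle is closed in the 6-(enolendo)-exo-trig mode by the new bond between the arm methyl carbon (later C4a) and the formyl carbon (later C5). The only stereocentre that survives, the quaternary carbon, is set by selection between the two enantiotopic arms under control of the chiral amine, whose protonated quinuclidine should hold the formyl oxygen by a hydrogen bond so that the enamine of one arm reaches the aldehyde through a chair-like transition state; the carbinol centre of 5 is erased by dehydration. Chemoselectivity for the formyl acceptor over a ketone–ketone aldol is secured because the aldehyde is the most electrophilic carbonyl group and cannot enolize (its α-carbon is quaternary), and because the ketone–ketone aldol is reversible while the condensation is not. Attack from the methyl side is secured by ring size, since the methylene-side enamine could only reach the formyl group through a four-membered ring.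

Step 3
Reactants: 6 (4R)-4-(3,4-dimethoxyphenyl)-4-(3-oxobutyl)cyclohex-2-en-1-one
Product: 7 (4R)-4-(3,4-dimethoxyphenyl)-2-iodo-4-(3-oxobutyl)cyclohex-2-en-1-one
Conditions: I2 (1.5 equiv), pyridine/CH2Cl2 (1:1), 0 °C to rt; aq. Na2S2O3 work-up
Reagents that add atoms: iodine, II
Why: α-Iodination of a cyclic enone by the Baylis–Hillman-type sequence (pyridine adds to C5, the enolate is iodinated at C4a, pyridine is eliminated), which acts only on the conjugated ketone and so marks the C4a side of the ring while the saturated methyl ketone and the quaternary centre stay untouched.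

Step 4
Reactants: 7 (4R)-4-(3,4-dimethoxyphenyl)-2-iodo-4-(3-oxobutyl)cyclohex-2-en-1-one; 8 3,3-diethoxyprop-1-ene (acrolein diethyl acetal)
Product: 10 (4R)-2-(3,3-diethoxypropyl)-4-(3,4-dimethoxyphenyl)-4-(3-oxobutyl)cyclohex-2-en-1-one, via alkylborane 9 (not isolated)
Conditions: 8, 9-BBN-H (0.5 M in THF), 0 °C to rt; then 7, PdCl2(dppf) (5 mol %), AsPh3 (10 mol %), Cs2CO3, DMF/THF/H2O, rt
Reagents that add atoms: none
Why: B-alkyl Suzuki–Miyaura coupling, well precedented for 2-iodocycloalkenones: anti-Markovnikov hydroboration gives the primary alkylborane 9, zerovalent palladium inserts into the vinylic C–I bond, and transmetalation and reductive elimination should form C4a–C4 without touching the ketones or the stereocentre.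

Step 5
Reactants: 10 (4R)-2-(3,3-diethoxypropyl)-4-(3,4-dimethoxyphenyl)-4-(3-oxobutyl)cyclohex-2-en-1-one
Product: 13 4-[(6S)-6-(3,4-dimethoxyphenyl)-5,6,7,8-tetrahydroquinolin-6-yl]butan-2-one, via keto aldehyde 11 (not isolated), via dihydropyridine tautomer 12 (not isolated)
Conditions: AcOH/H2O (4:1), 50 °C; then NH4OAc (10 equiv), 90 °C
Reagents that add atoms: ammonium acetate, CC(=O)[O-].[NH4+]
Why: Pyridine synthesis by cyclocondensation of a 1,5-dicarbonyl compound with ammonia: acetal hydrolysis frees aldehyde 11, NH3 condenses with C2 and C8a, and the unsaturation that a saturated 1,5-diketone would need from an oxidant is supplied by the C4a=C5 enone bond, which shifts into the ring (12 to 13) and leaves C5 as CH2, the stereocentre not being involved (its descriptor changes only through the priority rules).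

Step 6
Reactants: 13 4-[(6S)-6-(3,4-dimethoxyphenyl)-5,6,7,8-tetrahydroquinolin-6-yl]butan-2-one
Product: 14 (2E)-4-[(6S)-6-(3,4-dimethoxyphenyl)-5,6,7,8-tetrahydroquinolin-6-yl]butan-2-one oxime
Conditions: NH2OH·HCl, NaOAc, EtOH/H2O, 60 °C
Reagents that add atoms: hydroxylamine hydrochloride, Cl.NO
Why: Oxime formation (condensation) at the only carbonyl group left, in which the E isomer with OH anti to the CH2 chain should predominate for steric reasons.

Step 7
Reactants: 14 (2E)-4-[(6S)-6-(3,4-dimethoxyphenyl)-5,6,7,8-tetrahydroquinolin-6-yl]butan-2-one oxime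
Product: 17 N-{2-[(6R)-6-(3,4-dimethoxyphenyl)-5,6,7,8-tetrahydroquinolin-6-yl]ethyl}acetamide, via oxime tosylate 15 (not isolated), via imidoyl tosylate 16 (not isolated)
Conditions: TsCl (1.2 equiv), pyridine, 0 °C to 40 °C; then H2O, NaHCO3
Reagents that add atoms: water, O
Why: Beckmann rearrangement: the CH2 group anti to the tosylate leaving group migrates from carbon to nitrogen, which inserts N between the chain and the acetyl carbon, and hydrolysis of 16 should give the N-alkylacetamide, with the ring nitrogen acting only as a base and the quaternary centre remote from the event.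

Step 8
Reactants: 17 N-{2-[(6R)-6-(3,4-dimethoxyphenyl)-5,6,7,8-tetrahydroquinolin-6-yl]ethyl}acetamide
Product: 18 N-{2-[(6R)-6-(3,4-dimethoxyphenyl)-5,6,7,8-tetrahydroquinolin-6-yl]ethyl}-N-methylacetamide
Conditions: NaH (1.1 equiv), THF, 0 °C; MeI (1.05 equiv), 0 °C to rt
Reagents that add atoms: iodomethane, CI
Why: N-Alkylation of a secondary amide through its sodium amidate (SN2), which is far more nucleophilic than the flanked pyridine nitrogen when only a slight excess of MeI is used at low temperature.

## Compound list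

1 | (3,4-dimethoxyphenyl)acetaldehyde | COc1ccc(CC=O)cc1OC | starting material
2 | but-3-en-2-one (methyl vinyl ketone) | CC(=O)C=C | starting material
3 | 2-(3,4-dimethoxyphenyl)-5-oxohexanal (racemic mono-Michael adduct, not isolated) | COc1ccc(C(C=O)CCC(C)=O)cc1OC | intermediate
4 | 2-(3,4-dimethoxyphenyl)-5-oxo-2-(3-oxobutyl)hexanal (achiral) | COc1ccc(C(C=O)(CCC(C)=O)CCC(C)=O)cc1OC | intermediate
5 | (4S)-4-(3,4-dimethoxyphenyl)-3-hydroxy-4-(3-oxobutyl)cyclohexan-1-one (both C3 epimers, not isolated) | COc1ccc([C@]2(CCC(C)=O)CCC(=O)CC2O)cc1OC | intermediate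
6 | (4R)-4-(3,4-dimethoxyphenyl)-4-(3-oxobutyl)cyclohex-2-en-1-one | COc1ccc([C@]2(CCC(C)=O)CCC(=O)C=C2)cc1OC | intermediate
7 | (4R)-4-(3,4-dimethoxyphenyl)-2-iodo-4-(3-oxobutyl)cyclohex-2-en-1-one | COc1ccc([C@]2(CCC(C)=O)CCC(=O)C(I)=C2)cc1OC | intermediate
8 | 3,3-diethoxyprop-1-ene (acrolein diethyl acetal) | C=CC(OCC)OCC | starting material
9 | 9-(3,3-diethoxypropyl)-9-borabicyclo[3.3.1]nonane (not isolated) | CCOC(CCB1C2CCCC1CCC2)OCC | intermediate
10 | (4R)-2-(3,3-diethoxypropyl)-4-(3,4-dimethoxyphenyl)-4-(3-oxobutyl)cyclohex-2-en-1-one | COc1ccc([C@]2(CCC(C)=O)CCC(=O)C(CCC(OCC)OCC)=C2)cc1OC | intermediate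
11 | 3-[(3R)-3-(3,4-dimethoxyphenyl)-6-oxo-3-(3-oxobutyl)cyclohex-1-en-1-yl]propanal (not isolated) | COc1ccc([C@]2(CCC(C)=O)CCC(=O)C(CCC=O)=C2)cc1OC | intermediate
12 | 4-[(6S)-6-(3,4-dimethoxyphenyl)-4,6,7,8-tetrahydroquinolin-6-yl]butan-2-one (not isolated) | COc1ccc([C@]2(CCC(C)=O)CCC3=NC=CCC3=C2)cc1OC | intermediate
13 | 4-[(6S)-6-(3,4-dimethoxyphenyl)-5,6,7,8-tetrahydroquinolin-6-yl]butan-2-one | COc1ccc([C@]2(CCC(C)=O)CCc3ncccc3C2)cc1OC | intermediate
14 | (2E)-4-[(6S)-6-(3,4-dimethoxyphenyl)-5,6,7,8-tetrahydroquinolin-6-yl]butan-2-one oxime | COc1ccc([C@]2(CC/C(C)=N/O)CCc3ncccc3C2)cc1OC | intermediate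
15 | (2E)-4-[(6S)-6-(3,4-dimethoxyphenyl)-5,6,7,8-tetrahydroquinolin-6-yl]butan-2-one O-(4-methylbenzenesulfonyl)oxime (not isolated) | COc1ccc([C@]2(CC/C(C)=N/OS(=O)(=O)c3ccc(C)cc3)CCc3ncccc3C2)cc1OC | intermediate
16 | 1-({2-[(6R)-6-(3,4-dimethoxyphenyl)-5,6,7,8-tetrahydroquinolin-6-yl]ethyl}imino)ethyl 4-methylbenzenesulfonate (not isolated) | COc1ccc([C@]2(CCN=C(C)OS(=O)(=O)c3ccc(C)cc3)CCc3ncccc3C2)cc1OC | intermediate
17 | N-{2-[(6R)-6-(3,4-dimethoxyphenyl)-5,6,7,8-tetrahydroquinolin-6-yl]ethyl}acetamide | COc1ccc([C@]2(CCNC(C)=O)CCc3ncccc3C2)cc1OC | intermediate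
18 | N-{2-[(6R)-6-(3,4-dimethoxyphenyl)-5,6,7,8-tetrahydroquinolin-6-yl]ethyl}-N-methylacetamide | COc1ccc([C@]2(CCN(C)C(C)=O)CCc3ncccc3C2)cc1OC | target

## Step count and risks

Total step count: 8. Longest linear sequence: 8 steps (1 to 18).

Steps most likely to fail:

Step 2 (Proposed new method). The catalyst may discriminate poorly between the two enantiotopic arms, or the remaining arm may add to the new enone in an intramolecular Michael reaction. The fallback sets out from 4 and comes back at 6. Compound 4 would be cyclized without stereocontrol (pyrrolidine, AcOH, toluene, 60 °C) through the racemic aldol adduct F1 to the racemic enone F2. F2 would be dehydrogenated with DDQ (dioxane, reflux) to the achiral cross-conjugated 4-(3,4-dimethoxyphenyl)-4-(3-oxobutyl)cyclohexa-2,5-dien-1-one F3. One of the two enantiotopic C=C bonds of F3 would then be reduced by an ene-reductase of the old yellow enzyme family (NADPH recycled with glucose and glucose dehydrogenase; enzyme chosen from a panel for the R product). This is a known desymmetrization of prochiral 4,4-disubstituted cyclohexadienones.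

Step 1. The sensitive arylacetaldehyde may self-condense, or the mono-adduct may close to a cyclohexenone before the second addition. The fallback sets out from 2 and comes back at 4. Compound 2 would be treated with HBr to give 4-bromobutan-2-one F4, which is ketalized with ethylene glycol (TsOH, benzene, reflux) to 2-(2-bromoethyl)-2-methyl-1,3-dioxolane F5. Commercial (3,4-dimethoxyphenyl)acetonitrile (COc1ccc(CC#N)cc1OC) would be dialkylated with F5 (NaH, DMSO/THF, rt) to the bis-ketal nitrile F6. Reduction with DIBAL-H (toluene, −78 °C) and aqueous work-up would give the bis-ketal aldehyde F7. Mild acid (PPTS, acetone/H2O) would free both ketones to give 4.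

Step 7. The methyl group may migrate instead of the chain (from the Z-oxime), which would give the isomeric N-methyl amide. The fallback sets out from 13 and comes back at 17. Iodoform cleavage of 13 (I2, aq. NaOH, dioxane, 0 °C to rt) would run through the triiodomethyl ketone F8 to 3-[(6S)-6-(3,4-dimethoxyphenyl)-5,6,7,8-tetrahydroquinolin-6-yl]propanoic acid F9. Curtius rearrangement (DPPA, Et3N, toluene, 80 °C) would pass through the acyl azide F10 to the isocyanate F11, with the alkyl–nitrogen bond formed by retentive migration of the chain only. Addition of MeMgBr (THF, −78 °C to 0 °C) to the isocyanate carbon would give acetamide 17.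

## Further compounds

F1 | step 2 | rac-4-(3,4-dimethoxyphenyl)-3-hydroxy-4-(3-oxobutyl)cyclohexan-1-one | COc1ccc(C2(CCC(C)=O)CCC(=O)CC2O)cc1OC
F2 | step 2 | rac-4-(3,4-dimethoxyphenyl)-4-(3-oxobutyl)cyclohex-2-en-1-one | COc1ccc(C2(CCC(C)=O)CCC(=O)C=C2)cc1OC
F3 | step 2 | 4-(3,4-dimethoxyphenyl)-4-(3-oxobutyl)cyclohexa-2,5-dien-1-one | COc1ccc(C2(CCC(C)=O)C=CC(=O)C=C2)cc1OC
F4 | step 1 | 4-bromobutan-2-one | CC(=O)CCBr
F5 | step 1 | 2-(2-bromoethyl)-2-methyl-1,3-dioxolane | CC1(CCBr)OCCO1
F6 | step 1 | 2-(3,4-dimethoxyphenyl)-4-(2-methyl-1,3-dioxolan-2-yl)-2-[2-(2-methyl-1,3-dioxolan-2-yl)ethyl]butanenitrile | COc1ccc(C(C#N)(CCC2(C)OCCO2)CCC2(C)OCCO2)cc1OC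
F7 | step 1 | 2-(3,4-dimethoxyphenyl)-4-(2-methyl-1,3-dioxolan-2-yl)-2-[2-(2-methyl-1,3-dioxolan-2-yl)ethyl]butanal | COc1ccc(C(C=O)(CCC2(C)OCCO2)CCC2(C)OCCO2)cc1OC
F8 | step 7 | 4-[(6S)-6-(3,4-dimethoxyphenyl)-5,6,7,8-tetrahydroquinolin-6-yl]-1,1,1-triiodobutan-2-one | COc1ccc([C@]2(CCC(=O)C(I)(I)I)CCc3ncccc3C2)cc1OC
F9 | step 7 | 3-[(6S)-6-(3,4-dimethoxyphenyl)-5,6,7,8-tetrahydroquinolin-6-yl]propanoic acid | COc1ccc([C@]2(CCC(=O)O)CCc3ncccc3C2)cc1OC
F10 | step 7 | 3-[(6S)-6-(3,4-dimethoxyphenyl)-5,6,7,8-tetrahydroquinolin-6-yl]propanoyl azide | COc1ccc([C@]2(CCC(=O)N=[N+]=[N-])CCc3ncccc3C2)cc1OC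
F11 | step 7 | (6R)-6-(3,4-dimethoxyphenyl)-6-(2-isocyanatoethyl)-5,6,7,8-tetrahydroquinoline | COc1ccc([C@]2(CCN=C=O)CCc3ncccc3C2)cc1OC
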